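A direct plan would hydroformylate methyl eugenol A1 to the linear aldehyde 4-(3,4-dimethoxyphenyl)butanal A2, would join A2 to hexadec-1-yne A3 in a zinc-mediated, amine-assisted allenation to 4-(icosa-4,5-dien-1-yl)-1,2-dimethoxybenzene A4, would hydrate allene A4 at its central carbon to 1-(3,4-dimethoxyphenyl)icosan-5-one A5, and would finally cleave both methyl ethers of A5. Its weakest steps would be:
- the central-carbon hydration of A4, because no established catalyst delivers water to the sp carbon of an unactivated 1,3-dialkylallene and π-acids favour the termini;
- the linear hydroformylation of A1, because isomerisation to the propenylarene and formation of the branched aldehyde would compete and pressure equipment would be needed;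
- the closing ether cleavage of A5, because it would add a step and a harsh Lewis acid without adding complexity.

The route would rest on the aryl–C1 bond and would treat the C5 ketone as the end point of a palladium chain walk. It exploits the unbranched methylene track C1–C4 that separates the ring carbon from C5, the only oxygen-bearing chain carbon. A C20 alkenol with its double bond at C1=C2 and its hydroxyl group at C5 and an unprotected 4-halocatechol would be joined in one redox-relay Heck arylation that forms the aryl–C1 bond, saturates C1–C4 and converts the carbinol into the ketone. The C5 oxygen would come from an aldehyde, C1–C4 from a Grignard reagent, and the catechol would enter free, so no allene hydration, hydroformylation or ether cleavage would remain.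

Key step: step 2

Remark on the chemistry: chain atoms are numbered C1 (benzylic) to C20 as in the name icosan-5-one; the target is achiral.

Step 1
Reactants: 1 hexadecanal, 2 but-3-en-1-ylmagnesium bromide (1.2 equiv, 0.5 M in THF)
Product: 4 racemic icos-1-en-5-ol, via bromomagnesium icos-1-en-5-olate 3 (not isolated)
Conditions: THF, 0 °C to rt, 2 h; then 1 M HCl, 0 °C
Reagents that add atoms: none
Why: Grignard 1,2-addition to an aliphatic aldehyde; alkoxide 3 is protonated on acidic work-up, and the new carbinol centre C5 is formed racemic, which is of no consequence because step 2 turns it into the carbonyl carbon.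

Step 2
Reactants: 4 racemic icos-1-en-5-ol (1.3 equiv), 5 4-bromocatechol (4-bromobenzene-1,2-diol, 1.0 equiv)
Product: 7 1-(3,4-dihydroxyphenyl)icosan-5-one, via enol 1-(3,4-dihydroxyphenyl)icos-4-en-5-ol 6 (not isolated)
Conditions: Pd(OAc)2 (5 mol%), n-Bu4NCl (2 equiv), LiCl (1 equiv), NaOAc (2.5 equiv), degassed DMF, 110 °C, Ar; then dilute aq HCl, extraction under N2
Reagents that add atoms: none
Why: Redox-relay (chain-walking) Heck arylation: zerovalent palladium, formed in situ from Pd(OAc)2, inserts into the C–Br bond of 5, the arylpalladium bromide adds syn across C1=C2 of 4 with the aryl group on the terminal carbon C1, and repeated syn β-hydride elimination and reinsertion carry palladium from C2 through C3 to C4, where elimination of the carbinol hydrogen at C5 gives enol 6, which tautomerises to the ketone, while NaOAc takes HBr from the palladium hydride bromide and regenerates zerovalent palladium. The closest known reaction type is the palladium-catalysed coupling of aryl halides with non-allylic ω-alkenols under ligand-free phase-transfer (Jeffery-type) conditions, which gives aryl-substituted aldehydes and ketones by the same migration over several methylene groups. No ring is closed and no stereocentre is formed; the racemic centre C5 of 4 becomes the planar carbonyl carbon. The step needs aryl delivery to C1 and not C2, which the monosubstituted unbranched alkene should secure sterically, and a walk that ends at C5 and not at a C1=C2 styrene, which should be secured by the unbranched C2–C4 track, by the chloride additives used for such migrations, and by the irreversible carbonyl formation at the only hydroxyl-bearing carbon, the thermodynamic sink for all alkene isomers that stay on palladium. The weak carboxylate base and the exclusion of air should leave the catechol largely protonated and unoxidised, and the hydroxyl groups, meta and para to bromine, do not hinder oxidative addition.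

**Compound list**

1 | hexadecanal | CCCCCCCCCCCCCCCC=O | starting material
2 | but-3-en-1-ylmagnesium bromide | C=CCC[Mg]Br | starting material
3 | bromomagnesium icos-1-en-5-olate (racemic, not isolated) | CCCCCCCCCCCCCCCC(O[Mg]Br)CCC=C | intermediate
4 | icos-1-en-5-ol (racemic) | CCCCCCCCCCCCCCCC(O)CCC=C | intermediate
5 | 4-bromocatechol (4-bromobenzene-1,2-diol) | Oc1ccc(Br)cc1O | starting material
6 | 1-(3,4-dihydroxyphenyl)icos-4-en-5-ol (enol, alkene geometry not defined, not isolated) | CCCCCCCCCCCCCCCC(O)=CCCCc1ccc(O)c(O)c1 | intermediate
7 | 1-(3,4-dihydroxyphenyl)icosan-5-one (achiral) | CCCCCCCCCCCCCCCC(=O)CCCCc1ccc(O)c(O)c1 | target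

Total step count: 2. Longest linear sequence: 2 steps.

Steps most likely to fail (the route has only two steps, so both are ranked, the key step first):

1. Step 2. Several processes could limit it:
   - palladium hydride may leave the chain before reaching C5, giving arylated alkenols instead of the ketone;
   - carbopalladation may place the aryl group on C2, giving a methyl-branched ketone;
   - unarylated 4 may be isomerised to the saturated ketone;
   - oxidative addition of the electron-rich bromide may be slow;
   - the catalyst may be deactivated by chelation or oxidation of the free catechol.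

   Fallback, from 4 and back at 7, with the aryl partner 1,2-bis(benzyloxy)-4-bromobenzene F1. Compound 4 would be hydroborated with 9-BBN (2.2 equiv, THF, rt; the hydroxyl group takes up one equivalent) to the borane 9-[5-(9-borabicyclo[3.3.1]nonan-9-yloxy)icosyl]-9-borabicyclo[3.3.1]nonane F2. Without isolation, F2 would be coupled with F1 in a B-alkyl Suzuki–Miyaura reaction (PdCl2(dppf), aq K3PO4, THF/DMF, 60 °C) to racemic 1-[3,4-bis(benzyloxy)phenyl]icosan-5-ol F3. Dess–Martin oxidation (CH2Cl2, rt) would give 1-[3,4-bis(benzyloxy)phenyl]icosan-5-one F4, and hydrogenolysis (H2, 1 atm, Pd/C, EtOAc/EtOH, rt) would release 7.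

2. Step 1. Enolisation and aldol self-condensation of the long-chain aldehyde, reduction of the aldehyde by β-hydride transfer from the Grignard reagent, or incomplete conversion of oligomerised aldehyde may lower the return of 4.

   Fallback, from 2 and back at 4. Compound 2 would be acylated with hexadecanoyl chloride F5 under iron catalysis (Fe(acac)3 3 mol%, THF, −78 °C) to icos-1-en-5-one F6. F6 would be reduced with NaBH4 (MeOH/THF, 0 °C) to 4.

**Further compounds**

F1 | step 2 | 1,2-bis(benzyloxy)-4-bromobenzene | Brc1ccc(OCc2ccccc2)c(OCc2ccccc2)c1
F2 | step 2 | 9-[5-(9-borabicyclo[3.3.1]nonan-9-yloxy)icosyl]-9-borabicyclo[3.3.1]nonane (racemic, not isolated) | CCCCCCCCCCCCCCCC(OB1C2CCCC1CCC2)CCCCB1C2CCCC1CCC2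
F3 | step 2 | 1-[3,4-bis(benzyloxy)phenyl]icosan-5-ol (racemic) | CCCCCCCCCCCCCCCC(O)CCCCc1ccc(OCc2ccccc2)c(OCc2ccccc2)c1
F4 | step 2 | 1-[3,4-bis(benzyloxy)phenyl]icosan-5-one | CCCCCCCCCCCCCCCC(=O)CCCCc1ccc(OCc2ccccc2)c(OCc2ccccc2)c1
F5 | step 1 | hexadecanoyl chloride | CCCCCCCCCCCCCCCC(=O)Cl
F6 | step 1 | icos-1-en-5-one | CCCCCCCCCCCCCCCC(=O)CCC=C
A1 | direct plan | methyl eugenol (4-allyl-1,2-dimethoxybenzene) | C=CCc1ccc(OC)c(OC)c1
A2 | direct plan | 4-(3,4-dimethoxyphenyl)butanal | O=CCCCc1ccc(OC)c(OC)c1
A3 | direct plan | hexadec-1-yne | CCCCCCCCCCCCCCC#C
A4 | direct plan | 4-(icosa-4,5-dien-1-yl)-1,2-dimethoxybenzene (racemic allene) | CCCCCCCCCCCCCCC=C=CCCCc1ccc(OC)c(OC)c1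
A5 | direct plan | 1-(3,4-dimethoxyphenyl)icosan-5-one | CCCCCCCCCCCCCCCC(=O)CCCCc1ccc(OC)c(OC)c1
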